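The runs were computed from invented constants.

**The cold gap.** I cannot read the cold out of larch and alder, since both ran at 20 °C: what −20 °C does to the rates stays a guess. You suspect that a slow feed is the gentler way, and I would put that to one quantity first.

| flask | D | G | temperature | remark | time |
|---|---|---|---|---|---|
| larch | 0.050 M | 0.050 M | 20 °C | run made earlier |  |
| alder | 0.10 M | 0.050 M | 20 °C | run made earlier |  |
| dawn | 0.050 M | 0.0500 M | 20 °C | everything together at the start | 4.0 h |
| winter | 0.050 M | 0.0500 M (fed, over 3.0 h) | 20 °C | all else is in the flask from the start; the feed brings no volume worth counting | 4.0 h |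
| spring | 0.050 M (fed, over 3.0 h) | 0.0500 M |  | the addition at −20 °C, then warmed to 20 °C; the feed brings no volume worth counting | 4.0 h |
| midnight | 0.050 M (fed, over 50 min) | 0.0500 M | 20 °C | all else is in the flask from the start; the feed brings no volume worth counting | 4.0 h |

- larch (time / h: L / %, D / %): 0.333: 26.7, 43.2; 0.667: 33.3, 26.2; 1.00: 34.0, 18.0; 2.00: 29.4, 10.3; 4.00: 21.4, 4.8
- alder (time / min: L / %, D / %): 5.00: 8.9, 67.8; 10.0: 13.9, 51.0; 15.0: 17.5, 39.4; 20.0: 19.7, 33.4; 25.0: 20.9, 28.9

(scatter of a reading: 0.5 percentage points)

- the best flask by amount of L, in percent of the D charged; "all alike" if 1.5 percentage points covers them all (dawn / winter / spring / midnight / all alike)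
- amount of L at the end, in percent of the D charged, dawn
- amount of L at the end, in percent of the D charged, winter
- amount of L at the end, in percent of the D charged, spring
- amount of L at the end, in percent of the D charged, midnight

- the earlier runs do not show what temperature does; that part of a forecast is a guess

**The waste ratio.** D leaves in two ways, into L with G or otherwise. At the first reading, the D lost and not found as L, per D found as L, is 1.13 in larch and 2.62 in alder, which has twice the D of larch and the same G. So I take this loss to grow with the ratio of D to G. Dividing the alder reading by its charge ratio gives 1.31, my waste ratio: D lost otherwise per D coupled when D and G stand equal, which is the inverse of the usual selectivity factor. It is a reading and carries their scatter. With d and g as fractions of equal charges, the share of lost D that becomes L is one over one plus the ratio times d/g, which begins at 43.3 %.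

**Both ends.** Spring has a cold end and a warm end. If the cold holds D and G apart, which is my guess, then the warm end is larch started late, with 1.00 h on its clock. So I read larch there and commit to 34.0 %. Dawn repeats larch at 21.4 %. Winter puts G slowly into a full charge of D, so g is small beside d early on and the share starts below 43.3 %; against your hunch, I place winter under dawn. Midnight feeds D into a full charge of G, so the share starts above 43.3 %, and I place it slightly over dawn.

**The flasks.** The forecast says spring at 37 % (29 % to 45 %), above my figure, with dawn 21.4 %, winter 13.5 % and midnight 24.5 %, the spring warming “stopping near the L maximum”. The flasks give spring 34.3 %, midnight 23.7 %, dawn 21.4 % and winter 17.8 %.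

    2 D → E (k = 0.330 M⁻¹ min⁻¹, Ea = 68.0 kJ mol⁻¹)
    L + Z → Q (k = 0.300 M⁻¹ min⁻¹, Ea = 67.0 kJ mol⁻¹)
    D + G ⇌ L + Z (K = 2.50, k = 0.510 M⁻¹ min⁻¹, Ea = 71.0 kJ mol⁻¹, ΔH = −13.0 kJ mol⁻¹)
    (constants at 20 °C)

**One neighbour.** At the change of temperature, spring held D 95.5 % and G 97.8 %, so its share began at 43.9 %, beside my 43.3 %. The neighbour is spring with G at 0.12 M, and the same ratio starts its share at 64.7 %. Keeping the warm clock and scaling the L of spring by the two shares gives 51.3 %. That neighbour flask ends with L at 48.6 %.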